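**Retrosynthetic overview**
- Target allylic alcohol ⇐ trans-(2S,3S) methyl enoate by ester reduction; the side chain comes in with methyl ferulate, so no protecting groups are needed.
- Dihydrofuran ring ⇐ O1–C2 closure of a (1S,2S)-1-aryl-2-(2-hydroxyaryl)propan-1-ol through the benzylic cation; the C3 methyl steers trans.
- Both stereocentres ⇐ racemic α-(2-hydroxyaryl)propiophenone by asymmetric transfer hydrogenation with dynamic kinetic resolution.
- Key C3–C3a bond ⇐ enolonium (α-keto cation equivalent on trivalent iodine) of 3',4'-dimethoxypropiophenone + the free ortho carbon of methyl ferulate; an enol α-carbon and a phenol ortho carbon are both normally nucleophilic.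
- Ring order: both benzene rings are bought; the dihydrofuran is the only ring formed (step 4).

Assumption: 3',4'-dimethoxypropiophenone, Koser's reagent, methyl (E)-ferulate and RuCl[(S,S)-TsDPEN](p-cymene) are bought; benzofuran numbering (O1, C2 aryl, C3 methyl) is used. The target is (2S,3S), trans.

**Route**

Step 1
Reactants: 1 1-(3,4-dimethoxyphenyl)propan-1-one
Product: 2 (Z)-[1-(3,4-dimethoxyphenyl)prop-1-enyloxy]trimethylsilane
Conditions: TMSOTf (1.2 equiv), Et3N (1.5 equiv), CH2Cl2, 0 °C → rt; pentane, filter, concentrate, use crude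
Reagents that add atoms: trimethylsilyl trifluoromethanesulfonate (TMSOTf), C[Si](C)(C)OS(=O)(=O)C(F)(F)F
Why: Soft enolisation and O-silylation of an aryl ethyl ketone (silyl enol ether formation) gives mainly the Z enol silane, and the geometry does not matter because the α-carbon becomes an epimerisable centre in step 2.

Step 2
Reactants: 2 (Z)-[1-(3,4-dimethoxyphenyl)prop-1-enyloxy]trimethylsilane; 3 [hydroxy(tosyloxy)iodo]benzene (Koser's reagent, PhI(OH)OTs); 4 methyl (E)-3-(4-hydroxy-3-methoxyphenyl)prop-2-enoate (methyl ferulate)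
Product: 6 racemic methyl (E)-3-{3-[1-(3,4-dimethoxyphenyl)-1-oxopropan-2-yl]-4-hydroxy-5-methoxyphenyl}prop-2-enoate, via enolonium tosylate 5 (not isolated)
Conditions: 3 (1.2 equiv), BF3·OEt2 (1.5 equiv, activator, not consumed), CH2Cl2, −78 °C; add 2 (1.25 equiv) slowly, 10 min; then 4 (1.0 equiv), −78 → −20 °C; quench cold with aq. NaHCO3/Na2S2O3
Reagents that add atoms: none
Why: Proposed new method: Koser's reagent/BF3 turns the enol silane into an enolonium species (a trivalent-iodine enolate, an α-keto cation equivalent), so the normally nucleophilic α-carbon becomes electrophilic; the phenol is added only after all trivalent iodine is bound as enolonium (to avoid phenol oxidation) and attacks through its only free ortho carbon (the site where vanillin-type phenols are halogenated), with C-alkylation expected over O-alkylation as in acid-mediated Friedel–Crafts alkylation of free phenols, then loses PhI and rearomatises; the closest known reaction type is the metal-free α-arylation of ketones through preformed enolonium species with electron-rich arenes and heteroarenes, and the new α-centre is left racemic on purpose for step 3.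

Step 3
Reactants: 6 racemic methyl (E)-3-{3-[1-(3,4-dimethoxyphenyl)-1-oxopropan-2-yl]-4-hydroxy-5-methoxyphenyl}prop-2-enoate
Product: 7 methyl (E)-3-{3-[(1S,2S)-1-(3,4-dimethoxyphenyl)-1-hydroxypropan-2-yl]-4-hydroxy-5-methoxyphenyl}prop-2-enoate
Conditions: RuCl[(S,S)-TsDPEN](p-cymene) (2 mol %), HCO2H (3 equiv), DBU (5 equiv), DMF, 40 °C; chromatography to remove the minor (1S,2R) diastereomer
Reagents that add atoms: none
Why: Noyori–Ikariya asymmetric transfer hydrogenation with dynamic kinetic resolution: DBU racemises the acidic α-aryl ketone centre through its enolate, the (S,S) catalyst gives the (1S) carbinol (same sense as acetophenone to (S)-1-phenylethanol) and is predicted to reduce the (S)-ketone fastest because its preferred face is then also the Felkin–Anh face, giving (1S,2S); the enoate C=C is not reduced, and removing the minor diastereomer here secures the C2 centre that alone survives into the product.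

Step 4
Reactants: 7 methyl (E)-3-{3-[(1S,2S)-1-(3,4-dimethoxyphenyl)-1-hydroxypropan-2-yl]-4-hydroxy-5-methoxyphenyl}prop-2-enoate
Product: 8 methyl (E)-3-[(2S,3S)-2-(3,4-dimethoxyphenyl)-7-methoxy-3-methyl-2,3-dihydro-1-benzofuran-5-yl]prop-2-enoate
Conditions: TsOH·H2O (10 mol %), CH2Cl2, 0 °C → rt
Reagents that add atoms: none
Why: Acid-mediated SN1 dehydrative cycloetherification: the 3,4-dimethoxybenzylic carbinol ionises to a p-methoxy-stabilised cation that the phenol oxygen captures in a five-membered closure anti to the C3 methyl, so the fixed (3S) centre gives the kinetically and thermodynamically preferred trans (2S) centre whatever the carbinol configuration, and the enoate is inert to the acid.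

Step 5
Reactants: 8 methyl (E)-3-[(2S,3S)-2-(3,4-dimethoxyphenyl)-7-methoxy-3-methyl-2,3-dihydro-1-benzofuran-5-yl]prop-2-enoate
Product: 9 (E)-3-[(2S,3S)-2-(3,4-dimethoxyphenyl)-7-methoxy-3-methyl-2,3-dihydro-1-benzofuran-5-yl]prop-2-en-1-ol
Conditions: i-Bu2AlH (3 equiv), CH2Cl2, −78 °C; aq. potassium sodium tartrate (KNaC4H4O6) work-up
Reagents that add atoms: none
Why: i-Bu2AlH 1,2-reduction of an (E)-cinnamate ester to the allylic alcohol (as in ferulate to coniferyl alcohol) leaves the alkene geometry, aryl ethers and both stereocentres untouched, and the neutral tartrate work-up protects the acid-sensitive cinnamyl alcohol.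

**Compound list**

1 | 1-(3,4-dimethoxyphenyl)propan-1-one | CCC(=O)c1ccc(OC)c(OC)c1 | starting material
2 | (Z)-[1-(3,4-dimethoxyphenyl)prop-1-enyloxy]trimethylsilane | C/C=C(\O[Si](C)(C)C)c1ccc(OC)c(OC)c1 | intermediate
3 | [hydroxy(tosyloxy)iodo]benzene (Koser's reagent) | OI(OS(=O)(=O)c1ccc(C)cc1)c1ccccc1 | starting material
4 | methyl (E)-3-(4-hydroxy-3-methoxyphenyl)prop-2-enoate (methyl ferulate) | COC(=O)/C=C/c1ccc(O)c(OC)c1 | starting material
5 | enolonium tosylate: (Z)-[1-(3,4-dimethoxyphenyl)prop-1-enyloxy](phenyl)(4-methylbenzenesulfonyloxy)iodane, drawn oxygen-bound | C/C=C(\OI(OS(=O)(=O)c1ccc(C)cc1)c1ccccc1)c1ccc(OC)c(OC)c1 | intermediate (not isolated)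
6 | racemic methyl (E)-3-{3-[1-(3,4-dimethoxyphenyl)-1-oxopropan-2-yl]-4-hydroxy-5-methoxyphenyl}prop-2-enoate | COC(=O)/C=C/c1cc(OC)c(O)c(C(C)C(=O)c2ccc(OC)c(OC)c2)c1 | intermediate
7 | methyl (E)-3-{3-[(1S,2S)-1-(3,4-dimethoxyphenyl)-1-hydroxypropan-2-yl]-4-hydroxy-5-methoxyphenyl}prop-2-enoate | COC(=O)/C=C/c1cc(OC)c(O)c([C@H](C)[C@H](O)c2ccc(OC)c(OC)c2)c1 | intermediate
8 | methyl (E)-3-[(2S,3S)-2-(3,4-dimethoxyphenyl)-7-methoxy-3-methyl-2,3-dihydro-1-benzofuran-5-yl]prop-2-enoate (trans) | COc1ccc([C@H]2Oc3c(OC)cc(/C=C/C(=O)OC)cc3[C@@H]2C)cc1OC | intermediate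
9 | (E)-3-[(2S,3S)-2-(3,4-dimethoxyphenyl)-7-methoxy-3-methyl-2,3-dihydro-1-benzofuran-5-yl]prop-2-en-1-ol (trans) | COc1ccc([C@H]2Oc3c(OC)cc(/C=C/CO)cc3[C@@H]2C)cc1OC | target

**Totals**

Total step count: 5. Longest linear sequence: 5 steps (1 → 2 → 6 → 7 → 8 → 9); 3 and 4 are bought and enter in step 2.

**Steps most likely to fail**

Step 2 is the most likely to fail. The risks are O-alkylation of the phenol to the α-aryloxy ketone, oxidation of the phenol by trivalent iodine, the modest ring nucleophilicity of a ferulate, and cyclodehydration of 6 to a benzofuran if the acidic mixture warms before the quench. The fallback sets out from 4 and comes back to the route at 6; it makes the C2–C3 bond with an acyl anion instead. Compound 4 is ortho-hydroxyalkylated through its ArOMgBr salt (EtMgBr, then CH3CHO, toluene, rt) to racemic methyl (E)-3-[4-hydroxy-3-(1-hydroxyethyl)-5-methoxyphenyl]prop-2-enoate F1. The benzylic hydroxyl is exchanged with 4-methylbenzenesulfinic acid (CH2Cl2, rt) to give racemic methyl (E)-3-{4-hydroxy-3-methoxy-5-[1-(4-methylbenzenesulfonyl)ethyl]phenyl}prop-2-enoate F2. F2 is then treated with 3,4-dimethoxybenzaldehyde, 3-ethyl-5-(2-hydroxyethyl)-4-methylthiazolium bromide (20 mol %) and Cs2CO3 in CH2Cl2 at rt. The base eliminates sulfinate to the ortho-quinone methide, and the Breslow intermediate of the aldehyde adds to its exocyclic carbon to give ketone 6.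

Step 3 is the second risk. Enolisation may be too slow for a dynamic resolution, or the catalyst may prefer the (R)-ketone, which would give the wrong α-series. Because C1 is erased in step 4, the diastereomer ratio here becomes the enantiomer ratio of 8. The fallback sets out from 6 and comes back to the route at 7; it uses catalyst-controlled reduction without racemisation, followed by diastereomer separation. Racemic 6 is reduced with (R)-2-methyl-CBS-oxazaborolidine (20 mol %) and BH3·SMe2 (2.5 equiv, one equivalent is taken by the phenol) in THF at −20 °C. Each ketone enantiomer gives a (1S) carbinol: alcohol 7 from (S)-6, and methyl (E)-3-{3-[(1S,2R)-1-(3,4-dimethoxyphenyl)-1-hydroxypropan-2-yl]-4-hydroxy-5-methoxyphenyl}prop-2-enoate F3 from (R)-6. The two diastereomers are separated on silica and 7 goes on to step 4, at a ceiling of 50 % yield. This delivers the (2S) series whichever ketone enantiomer a dynamic catalyst would have preferred.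

Step 4 is the third risk. It may give a cis/trans mixture, erode C3 through alkene formation from the open cation, or give intermolecular benzylation. The fallback sets out from 7 and comes back to the route at 8; it separates ring closure from stereo-equilibration. Mitsunobu closure (PPh3, DIAD, THF, 0 °C) forms the ring under neutral conditions with inversion at the carbinol, giving mainly the cis ester methyl (E)-3-[(2R,3S)-2-(3,4-dimethoxyphenyl)-7-methoxy-3-methyl-2,3-dihydro-1-benzofuran-5-yl]prop-2-enoate F4. F4, or any cis/trans mixture, is then equilibrated at C2 with TFA (2 equiv) in CH2Cl2 at 0 °C through reversible opening of the p-methoxybenzylic C2–O bond, which gives the trans ester 8.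

**Further compounds**

F1 | step 2 | racemic methyl (E)-3-[4-hydroxy-3-(1-hydroxyethyl)-5-methoxyphenyl]prop-2-enoate | COC(=O)/C=C/c1cc(OC)c(O)c(C(C)O)c1
F2 | step 2 | racemic methyl (E)-3-{4-hydroxy-3-methoxy-5-[1-(4-methylbenzenesulfonyl)ethyl]phenyl}prop-2-enoate | COC(=O)/C=C/c1cc(OC)c(O)c(C(C)S(=O)(=O)c2ccc(C)cc2)c1
F3 | step 3 | methyl (E)-3-{3-[(1S,2R)-1-(3,4-dimethoxyphenyl)-1-hydroxypropan-2-yl]-4-hydroxy-5-methoxyphenyl}prop-2-enoate | COC(=O)/C=C/c1cc(OC)c(O)c([C@@H](C)[C@H](O)c2ccc(OC)c(OC)c2)c1
F4 | step 4 | methyl (E)-3-[(2R,3S)-2-(3,4-dimethoxyphenyl)-7-methoxy-3-methyl-2,3-dihydro-1-benzofuran-5-yl]prop-2-enoate (cis) | COc1ccc([C@@H]2Oc3c(OC)cc(/C=C/C(=O)OC)cc3[C@@H]2C)cc1OC
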